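**Plan**

- Germacranolide locants are used: carbocycle C1–C10, lactone carbons C11–C13, ester carbon C14, methyl C15. Retrosynthesis removes the 4,5-epoxide oxygen and the O8 angelate, then cuts C4=C5 (ring-closing metathesis), C11–C7 together with C11=C13 (tethered phosphonoacetate, then formaldehyde), C5–C6 (vinyl addition), C10–C14 (carbonylation) and C9–C10 (alkynylation).
- Enabling feature: in the γ-lactone the ring oxygen on C6 and ring carbon C7 lie next to the oxygenated C8. This O–C6–C7–C8–O array is a 2,3-epoxy alcohol in disguise. A carbon nucleophile held on the C6 oxygen by the two-atom acyl tether C12–C11 can reach only C7, by 5-exo opening of a C7–C8 epoxide, and this frees O8 alone for the angelate.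
- Forward order: the open chain is joined first (alkyne + enal, hydrostannation/iodination, carbonylation, vinylation). Then follow the epoxide, the tether, the lactone ring (key step), the angelate, the ten-membered ring (metathesis), the 4,5-epoxide and desilylation.
- Stereochemistry: C9 comes from catalytic asymmetric alkynylation. C6 comes from catalytic asymmetric vinylation and is inverted by the Mitsunobu reaction that installs the tether. C7 and C8 come from Sharpless epoxidation, C7 being inverted in the key step. C4/C5 come from substrate-controlled epoxidation of the Z-alkene. The C1=C10 geometry comes from syn-hydrostannation and the C4=C5 geometry from ring closure.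

Key step: step 10

Assumption: the (S,S)-ProPhenol–zinc catalyst is taken to give the (4R)-alcohol 5 from enal 3; if the opposite sense is found, the (R,R)-ligand is used with no other change.

Remark: CIP descriptors in names refer to the compound named; they change along the route without any change in geometry, because substituent priorities change.

**Route**

Step 1
Reactants: 1 hex-5-yn-2-one
Product: 2 2-methylhex-1-en-5-yne
Conditions: Ph3PCH3Br, KOtBu, Et2O, 0 °C to rt; distilled and used as a solution
Reagents that add atoms: methyltriphenylphosphonium bromide, [Br-].C[P+](c1ccccc1)(c1ccccc1)c1ccccc1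
Why: Wittig methylenation of the methyl ketone; the ylide is not basic enough to consume the terminal alkyne.

Step 2
Reactants: 2 2-methylhex-1-en-5-yne; 3 (E)-4,4-dimethoxybut-2-enal
Product: 5 (2E,4R)-1,1-dimethoxy-9-methyldeca-2,9-dien-5-yn-4-ol, via methylzinc acetylide 4 (not isolated)
Conditions: (S,S)-ProPhenol (10 mol%), Ph3PO (20 mol%), Me2Zn, toluene, 0 °C
Reagents that add atoms: none
Why: Zinc–ProPhenol asymmetric alkynylation of an α,β-unsaturated aldehyde (Trost alkynylation) by the alkynylzinc formed in the flask; the dinuclear zinc catalyst selects the aldehyde face and sets C9.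

Step 3
Reactants: 5 (2E,4R)-1,1-dimethoxy-9-methyldeca-2,9-dien-5-yn-4-ol
Product: 7 (2E,4R,5E)-5-iodo-1,1-dimethoxy-9-methyldeca-2,5,9-trien-4-ol, via vinylstannane 6 (not isolated)
Conditions: PdCl2(PPh3)2 (3 mol%), Bu3SnH, THF, 0 °C; then I2, CH2Cl2, 0 °C
Reagents that add atoms: iodine, [I][I]
Why: Hydroxyl-directed palladium-catalysed syn-hydrostannation puts tin on the alkyne carbon next to the carbinol with hydrogen cis to it, and iododestannylation with retention gives the vinyl iodide in which C9 and C2 are cis, the geometry of the future C1=C10 bond.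

Step 4
Reactants: 7 (2E,4R,5E)-5-iodo-1,1-dimethoxy-9-methyldeca-2,5,9-trien-4-ol
Product: 8 tert-butyl{[(2E,4R,5E)-5-iodo-1,1-dimethoxy-9-methyldeca-2,5,9-trien-4-yl]oxy}dimethylsilane
Conditions: TBSCl, imidazole, DMF, rt
Reagents that add atoms: tert-butyldimethylsilyl chloride, CC(C)(C)[Si](C)(C)Cl
Why: Silylation under neutral conditions that leave the dimethyl acetal intact; the silyl ether masks O9 until the last step.

Step 5
Reactants: 8 tert-butyl{[(2E,4R,5E)-5-iodo-1,1-dimethoxy-9-methyldeca-2,5,9-trien-4-yl]oxy}dimethylsilane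
Product: 9 methyl (2E)-2-[(1R,2E)-1-{[tert-butyl(dimethyl)silyl]oxy}-4,4-dimethoxybut-2-en-1-yl]-6-methylhepta-2,6-dienoate
Conditions: PdCl2(PPh3)2 (5 mol%), CO (1 atm), Et3N, MeOH–DMF, 60 °C
Reagents that add atoms: carbon monoxide, [C-]#[O+]; methanol, CO
Why: Palladium-catalysed methoxycarbonylation of the vinyl iodide (oxidative addition, CO insertion, methanolysis) installs C14 with retention of alkene geometry.

Step 6
Reactants: 9 methyl (2E)-2-[(1R,2E)-1-{[tert-butyl(dimethyl)silyl]oxy}-4,4-dimethoxybut-2-en-1-yl]-6-methylhepta-2,6-dienoate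
Product: 10 methyl (2E)-2-[(1R,2E)-1-{[tert-butyl(dimethyl)silyl]oxy}-4-oxobut-2-en-1-yl]-6-methylhepta-2,6-dienoate
Conditions: PPTS (cat.), acetone–H2O, rt
Reagents that add atoms: water, O
Why: Mild acid hydrolysis of the allylic dimethyl acetal, which is far more labile than the silyl ether, unmasks the (E)-enal.

Step 7
Reactants: 10 methyl (2E)-2-[(1R,2E)-1-{[tert-butyl(dimethyl)silyl]oxy}-4-oxobut-2-en-1-yl]-6-methylhepta-2,6-dienoate; 11 vinylmagnesium bromide
Product: 13 methyl (2E)-2-[(1R,2E,4R)-1-{[tert-butyl(dimethyl)silyl]oxy}-4-hydroxyhexa-2,5-dien-1-yl]-6-methylhepta-2,6-dienoate, via divinylzinc 12 (not isolated)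
Conditions: 11, ZnCl2, THF, 0 °C, then 1,4-dioxane and filtration; (+)-MIB (10 mol%), toluene–hexane, −20 °C
Reagents that add atoms: none
Why: Amino-alcohol-catalysed enantioselective addition of divinylzinc (Oppolzer-type vinylation) is 1,2-selective and spares the ester; the zinc–MIB complex selects the aldehyde face to give the (R)-carbinol at C6, the sense being opposite to that of the (−)-ligand in dialkylzinc additions.

Step 8
Reactants: 13 methyl (2E)-2-[(1R,2E,4R)-1-{[tert-butyl(dimethyl)silyl]oxy}-4-hydroxyhexa-2,5-dien-1-yl]-6-methylhepta-2,6-dienoate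
Product: 14 methyl (2E)-2-[(S)-{[tert-butyl(dimethyl)silyl]oxy}{(2S,3R)-3-[(1R)-1-hydroxyprop-2-en-1-yl]oxiran-2-yl}methyl]-6-methylhepta-2,6-dienoate
Conditions: Ti(OiPr)4 (20 mol%), D-(−)-DIPT (24 mol%), TBHP, 4 Å molecular sieves, CH2Cl2, −20 °C
Reagents that add atoms: tert-butyl hydroperoxide, CC(C)(C)OO
Why: Sharpless asymmetric epoxidation of the secondary allylic alcohol: with D-(−)-DIPT the (R)-carbinol is the fast-reacting substrate and its E-alkene is epoxidised erythro, setting C7 and C8, while the vinyl group (mismatched, monosubstituted) and the non-allylic alkenes should stay untouched.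

Step 9
Reactants: 14 methyl (2E)-2-[(S)-{[tert-butyl(dimethyl)silyl]oxy}{(2S,3R)-3-[(1R)-1-hydroxyprop-2-en-1-yl]oxiran-2-yl}methyl]-6-methylhepta-2,6-dienoate; 15 (diethoxyphosphoryl)acetic acid
Product: 16 methyl (2E)-2-[(S)-{[tert-butyl(dimethyl)silyl]oxy}{(2S,3R)-3-[(1S)-1-{[(diethoxyphosphoryl)acetyl]oxy}prop-2-en-1-yl]oxiran-2-yl}methyl]-6-methylhepta-2,6-dienoate
Conditions: PPh3, DIAD, toluene, 0 °C to rt
Reagents that add atoms: none
Why: Mitsunobu esterification with inversion at C6 turns the erythro into the threo epoxy ester and installs the phosphonoacetate tether in the same operation.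

Step 10
Reactants: 16 methyl (2E)-2-[(S)-{[tert-butyl(dimethyl)silyl]oxy}{(2S,3R)-3-[(1S)-1-{[(diethoxyphosphoryl)acetyl]oxy}prop-2-en-1-yl]oxiran-2-yl}methyl]-6-methylhepta-2,6-dienoate
Product: 18 methyl (2E)-2-[(1S,2S)-1-{[tert-butyl(dimethyl)silyl]oxy}-2-[(2S,3R)-2-ethenyl-4-methylidene-5-oxooxolan-3-yl]-2-hydroxyethyl]-6-methylhepta-2,6-dienoate, via phosphonolactone 17 (not isolated)
Conditions: KOtBu (1.0 equiv), THF, 0 to 40 °C; then (CH2O)n, 0 °C to rt
Reagents that add atoms: formaldehyde (from paraformaldehyde), C=O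
Why: Proposed new method: KOtBu deprotonates the phosphonoacetate CH2 of 16 and the stabilised carbanion attacks C7 of the epoxy ester in a 5-exo-tet SN2 opening anti to the C7–O bond, which forms C11–C7 and closes the γ-lactone (O–C6–C7–C11–C12); the C8 alkoxide set free is quenched at once by the acidic C11–H of 17, and the carbanion so regenerated olefinates formaldehyde (Horner–Wadsworth–Emmons) to give the C11=C13 methylene. The closest known reactions are the intermolecular phosphonoacetate–epoxide lactone annulation, the telescoped intramolecular Michael/olefination of ester-tethered phosphonoacetates and the carbamate-tethered C2 opening of 2,3-epoxy alcohols; the new element is an ester-tethered carbon nucleophile on an epoxide. C7 is the only stereocentre made and it is set by inversion of the Sharpless epoxide, so the threo ester gives the 6,7-cis lactone, while C8 keeps its configuration and emerges as the one free hydroxyl, ready for the angelate. The step needs C7 over C8 regioselectivity and a harmless alkoxide: the O–C12–C11 tether reaches C7 in line with the breaking C–O bond only in the 5-exo mode, the 6-endo path to C8 has no cation-stabilising group and is screened by the C9 silyl ether, and internal proton transfer to the delocalised phosphonate anion removes the alkoxide before it can translactonise, attack the C14 ester or take the silyl group. Delocalisation of the carbanion into the acyl group also eases rotation to the s-cis ester rotamer that ring closure requires.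

Step 11
Reactants: 18 methyl (2E)-2-[(1S,2S)-1-{[tert-butyl(dimethyl)silyl]oxy}-2-[(2S,3R)-2-ethenyl-4-methylidene-5-oxooxolan-3-yl]-2-hydroxyethyl]-6-methylhepta-2,6-dienoate; 19 angelic acid
Product: 21 O8-angelate of 18 (seco-diene), via mixed anhydride 20 (not isolated)
Conditions: 19, 2,4,6-trichlorobenzoyl chloride, Et3N, toluene, rt; then 18, 80 °C
Reagents that add atoms: none
Why: Yamaguchi mixed-anhydride acylation of the hindered C8 alcohol without DMAP, conditions under which the angeloyl group should transfer without Z to E isomerisation.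

Step 12
Reactants: 21 O8-angelate of 18 (seco-diene)
Product: 22 ten-membered (4Z)-alkene (9-O-TBS-4,5-deoxy precursor of the target)
Conditions: second-generation Grubbs catalyst (10 mol%), toluene (1 mM), 80 °C
Reagents that add atoms: none
Why: Ring-closing metathesis should initiate at the C6 vinyl group and close on the 1,1-disubstituted alkene; the cis-fused lactone and the cis C1=C10 bond hold the two ends together, the ten-membered ring favours the Z trisubstituted alkene, and the conjugated alkenes are poor metathesis partners.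

Step 13
Reactants: 22 ten-membered (4Z)-alkene
Product: 23 9-O-TBS ether of the target
Conditions: mCPBA, NaHCO3, CH2Cl2, 0 °C
Reagents that add atoms: mCPBA, OOC(=O)c1cccc(Cl)c1
Why: Prilezhaev epoxidation is chemoselective for the only electron-rich alkene; A(1,3) strain places C6–H in the plane of the Z-alkene, the carbocycle covers one face, and the peracid should add to the other, the one bearing the lactone oxygen, giving the (4R,5S)-epoxide.

Step 14
Reactants: 23 9-O-TBS ether of the target
Product: 24 target CNP0251641.1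
Conditions: HF·pyridine, pyridine, THF, 0 °C to rt
Reagents that add atoms: none
Why: Buffered fluoride desilylation under mildly acidic conditions avoids acyl migration from O8 to O9 and should leave the epoxide and the α-methylene lactone intact.

**Compound list**

1 | hex-5-yn-2-one | CC(=O)CCC#C | starting material
2 | 2-methylhex-1-en-5-yne | C=C(C)CCC#C | intermediate
3 | (E)-4,4-dimethoxybut-2-enal | COC(OC)/C=C/C=O | starting material
4 | methyl(5-methylhex-5-en-1-yn-1-yl)zinc | C[Zn]C#CCCC(C)=C | intermediate
5 | (2E,4R)-1,1-dimethoxy-9-methyldeca-2,9-dien-5-yn-4-ol | COC(OC)/C=C/[C@@H](O)C#CCCC(C)=C | intermediate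
6 | (2E,4R,5E)-1,1-dimethoxy-9-methyl-5-(tributylstannyl)deca-2,5,9-trien-4-ol | COC(OC)/C=C/[C@@H](O)/C(=C\CCC(C)=C)[Sn](CCCC)(CCCC)CCCC | intermediate
7 | (2E,4R,5E)-5-iodo-1,1-dimethoxy-9-methyldeca-2,5,9-trien-4-ol | COC(OC)/C=C/[C@@H](O)/C(I)=C\CCC(C)=C | intermediate
8 | tert-butyl{[(2E,4R,5E)-5-iodo-1,1-dimethoxy-9-methyldeca-2,5,9-trien-4-yl]oxy}dimethylsilane | COC(OC)/C=C/[C@@H](O[Si](C)(C)C(C)(C)C)/C(I)=C\CCC(C)=C | intermediate
9 | methyl (2E)-2-[(1R,2E)-1-{[tert-butyl(dimethyl)silyl]oxy}-4,4-dimethoxybut-2-en-1-yl]-6-methylhepta-2,6-dienoate | COC(OC)/C=C/[C@@H](O[Si](C)(C)C(C)(C)C)/C(C(=O)OC)=C\CCC(C)=C | intermediate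
10 | methyl (2E)-2-[(1R,2E)-1-{[tert-butyl(dimethyl)silyl]oxy}-4-oxobut-2-en-1-yl]-6-methylhepta-2,6-dienoate | O=C/C=C/[C@@H](O[Si](C)(C)C(C)(C)C)/C(C(=O)OC)=C\CCC(C)=C | intermediate
11 | vinylmagnesium bromide | C=C[Mg]Br | starting material
12 | divinylzinc | C=C[Zn]C=C | intermediate
13 | methyl (2E)-2-[(1R,2E,4R)-1-{[tert-butyl(dimethyl)silyl]oxy}-4-hydroxyhexa-2,5-dien-1-yl]-6-methylhepta-2,6-dienoate | C=C[C@@H](O)/C=C/[C@@H](O[Si](C)(C)C(C)(C)C)/C(C(=O)OC)=C\CCC(C)=C | intermediate
14 | erythro epoxy alcohol: methyl (2E)-2-[(S)-{[tert-butyl(dimethyl)silyl]oxy}{(2S,3R)-3-[(1R)-1-hydroxyprop-2-en-1-yl]oxiran-2-yl}methyl]-6-methylhepta-2,6-dienoate | C=C[C@@H](O)[C@H]1O[C@@H]1[C@@H](O[Si](C)(C)C(C)(C)C)/C(C(=O)OC)=C\CCC(C)=C | intermediate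
15 | (diethoxyphosphoryl)acetic acid | CCOP(=O)(OCC)CC(=O)O | starting material
16 | threo phosphonoacetate: methyl (2E)-2-[(S)-{[tert-butyl(dimethyl)silyl]oxy}{(2S,3R)-3-[(1S)-1-{[(diethoxyphosphoryl)acetyl]oxy}prop-2-en-1-yl]oxiran-2-yl}methyl]-6-methylhepta-2,6-dienoate | CCOP(=O)(OCC)CC(=O)O[C@@H](C=C)[C@H]1O[C@@H]1[C@@H](O[Si](C)(C)C(C)(C)C)/C(C(=O)OC)=C\CCC(C)=C | intermediate
17 | α-phosphono lactone: 18 with H and P(O)(OEt)2 on C11 in place of the methylene (C11 epimers) | CCOP(=O)(OCC)C1C(=O)O[C@@H](C=C)[C@H]1[C@H](O)[C@@H](O[Si](C)(C)C(C)(C)C)/C(C(=O)OC)=C\CCC(C)=C | intermediate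
18 | methyl (2E)-2-[(1S,2S)-1-{[tert-butyl(dimethyl)silyl]oxy}-2-[(2S,3R)-2-ethenyl-4-methylidene-5-oxooxolan-3-yl]-2-hydroxyethyl]-6-methylhepta-2,6-dienoate | C=C1C(=O)O[C@@H](C=C)[C@H]1[C@H](O)[C@@H](O[Si](C)(C)C(C)(C)C)/C(C(=O)OC)=C\CCC(C)=C | intermediate
19 | angelic acid, (Z)-2-methylbut-2-enoic acid | C/C=C(/C)C(=O)O | starting material
20 | angelic 2,4,6-trichlorobenzoic anhydride | C/C=C(/C)C(=O)OC(=O)c1c(Cl)cc(Cl)cc1Cl | intermediate
21 | O8-angelate of 18 (6,7-cis lactone; C6 vinyl; O9 TBS; isopropenyl chain end) | C=C1C(=O)O[C@@H](C=C)[C@H]1[C@H](OC(=O)/C(C)=C\C)[C@@H](O[Si](C)(C)C(C)(C)C)/C(C(=O)OC)=C\CCC(C)=C | intermediate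
22 | ten-membered (4Z)-alkene: the target lacking the epoxide oxygen, O9 as TBS ether | C=C1C(=O)O[C@@H]2[C@H]1[C@H](OC(=O)/C(C)=C\C)[C@@H](O[Si](C)(C)C(C)(C)C)/C(C(=O)OC)=C\CC/C(C)=C\2 | intermediate
23 | 9-O-TBS ether of the target | C=C1C(=O)O[C@@H]2[C@H]1[C@H](OC(=O)/C(C)=C\C)[C@@H](O[Si](C)(C)C(C)(C)C)/C(C(=O)OC)=C\CC[C@@]1(C)O[C@@H]21 | intermediate
24 | CNP0251641.1: methyl (4R,5S,6R,7R,8S,9S)-8-angeloyloxy-4,5-epoxy-9-hydroxy-germacra-1(10),11(13)-dien-12,6-olid-14-oate | C=C1C(=O)O[C@@H]2[C@H]1[C@H](OC(=O)/C(C)=C\C)[C@@H](O)/C(C(=O)OC)=C\CC[C@@]1(C)O[C@@H]21 | target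

**Summary**

Total steps: 14. Longest linear sequence: 14 (1 to 24).

Steps most likely to fail:

1. Step 10 (proposed new method). The delocalised carbanion may be too poor a nucleophile, or too reluctant to reach the s-cis ester rotamer, to open the epoxide. The liberated C8 alkoxide may instead transfer an acyl group (translactonisation to the 12,8-olide, or lactonisation on the C14 ester) or take the silyl group. The fallback uses known chemistry, sets out from 14 and comes back at 21. Mitsunobu inversion of 14 with 4-nitrobenzoic acid (PPh3, DIAD) gives the threo 4-nitrobenzoate F1. Lithium (trimethylsilyl)acetylide with BF3·OEt2 (THF, −78 °C) opens the epoxide with inversion; attack is expected at C7 because C8 is screened by the fully substituted C9, giving the alkynyl carbinol F2. Yamaguchi angeloylation as in step 11 gives the angelate F3. K2CO3 in MeOH at 0 °C removes the activated 4-nitrobenzoate and the C-silyl group to give the homopropargylic alcohol F4. Palladium-catalysed cyclocarbonylation of F4 (PdCl2, thiourea, CO, acetone, 50 °C) then builds the α-methylene lactone by C–O and C–C bond formation at C12 and returns 21.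

2. Step 12. Oligomerisation may outrun ring closure, because the 1,1-disubstituted alkene engages slowly and the ten-membered ring is strained, and some E alkene may form. The fallback changes the ring-closing substrate and the order of events: it sets out from 18 and comes back at 22. Metathesis is run on the free alcohol 18, which lacks the bulky C8 ester and can hydrogen-bond to the C14 ester, to give the macrocyclic alcohol F5. F5 is then angeloylated as in step 11 to give 22.

3. Step 13. Facial selectivity may be poor if the macrocycle populates a conformer in which the lactone oxygen, not C6–H, eclipses the alkene, so that the peracid meets the wrong face. The fallback replaces direct oxygen transfer by anti addition and closure, which delivers the epoxide oxygen to the face opposite to the exposed one; it sets out from 22 and comes back at 23. NBS in aqueous acetone gives the trans-bromohydrin F6 (bromine at C5 on the exposed face, hydroxyl at the tertiary C4). K2CO3 in acetone closes it with inversion at C5 to give 23.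

Further compounds
F1 | step 10 | threo 4-nitrobenzoate: 4-nitrobenzoate of the C6 epimer of 14 | O=C(O[C@@H](C=C)[C@H]1O[C@@H]1[C@@H](O[Si](C)(C)C(C)(C)C)/C(C(=O)OC)=C\CCC(C)=C)c1ccc(cc1)[N+](=O)[O-]
F2 | step 10 | alkynyl carbinol: C7 (trimethylsilyl)ethynyl, C8 hydroxyl, C6 4-nitrobenzoate | O=C(O[C@@H](C=C)[C@H](C#C[Si](C)(C)C)[C@H](O)[C@@H](O[Si](C)(C)C(C)(C)C)/C(C(=O)OC)=C\CCC(C)=C)c1ccc(cc1)[N+](=O)[O-]
F3 | step 10 | O8-angelate of F2 | O=C(O[C@@H](C=C)[C@H](C#C[Si](C)(C)C)[C@H](OC(=O)/C(C)=C\C)[C@@H](O[Si](C)(C)C(C)(C)C)/C(C(=O)OC)=C\CCC(C)=C)c1ccc(cc1)[N+](=O)[O-]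
F4 | step 10 | homopropargylic alcohol: C6 hydroxyl, C7 ethynyl, C8 angelate | O[C@@H](C=C)[C@H](C#C)[C@H](OC(=O)/C(C)=C\C)[C@@H](O[Si](C)(C)C(C)(C)C)/C(C(=O)OC)=C\CCC(C)=C
F5 | step 12 | macrocyclic alcohol: 22 with free C8 hydroxyl | C=C1C(=O)O[C@@H]2[C@H]1[C@H](O)[C@@H](O[Si](C)(C)C(C)(C)C)/C(C(=O)OC)=C\CC/C(C)=C\2
F6 | step 13 | trans-bromohydrin of 22: C4 tertiary alcohol, C5 bromide | C=C1C(=O)O[C@@H]2[C@H]1[C@H](OC(=O)/C(C)=C\C)[C@@H](O[Si](C)(C)C(C)(C)C)/C(C(=O)OC)=C\CC[C@@](C)(O)[C@@H]2Br
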